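## Retrosynthetic overview

1. The C(sp)–C(sp2) bond is cut last: Sonogashira coupling of a terminal-alkyne dioxane acid with (E)-1-iodoundec-1-ene (from oct-1-yne and 1-bromopropane by alkyne zipper and hydrozirconation–iodination).
2. The 1,2-dioxane (the only ring of the target, formed last) comes from intramolecular SN2 opening of a (4R)-β-lactone at C4 by a hydroperoxy ketal. This inverts C4 to C6 (S) and frees the CH2CO2H arm; the ketal carbon is then equilibrated to 3R.
3. The hydroperoxy ketal comes from ozonolysis of a 1,1-disubstituted alkene in methanol.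
4. The β-lactone (second ring) comes from ring-expanding carbonylation of a terminal (R)-epoxide, oxirane → oxetan-2-one, with retention at the stereocentre. This is the pivotal skeletal step: it brings in the carboxyl carbon and turns C6 into an SN2 electrophile.
5. The epoxide (first ring) comes from dilithiated isoprenol and (R)-epichlorohydrin, followed by a three-carbon extension with lithiated 1-(trimethylsilyl)propyne. Ring order: oxirane → oxetan-2-one → 1,2-dioxane.

Assumption: the (3R,6S) target is the thermodynamic C3 anomer (axial OMe, both carbon substituents equatorial), so acid/MeOH equilibration of the peroxyketal carbon converges on it.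

## Route

Step 1
Reactants: 1 3-methylbut-3-en-1-ol (isoprenol); 2 (2R)-2-(chloromethyl)oxirane [(R)-epichlorohydrin]
Product: 5 3-methylidene-5-[(2R)-oxiran-2-yl]pentan-1-ol, via dilithiated isoprenol 3 (not isolated), via chlorohydrin 4 (not isolated)
Conditions: n-BuLi (2.1 equiv), TMEDA, Et2O/hexane, 0 °C to rt; added to 2 (1.1 equiv), Et2O, −78 to −30 °C; then 2 M aq NaOH, rt
Reagents that add atoms: none
Why: Alkoxide-directed allylic lithiation gives a symmetrical 2-substituted allyl anion that opens the epoxide of 2 at its CH2 (SN2), and Williamson closure of the chlorohydrin builds the new oxirane, so the C–O stereocentre of 2 is never broken and arrives as (R).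

Step 2
Reactants: 5 3-methylidene-5-[(2R)-oxiran-2-yl]pentan-1-ol; 6 trimethyl(prop-1-yn-1-yl)silane
Product: 9 trimethyl{6-methylidene-8-[(2R)-oxiran-2-yl]oct-1-yn-1-yl}silane, via triflate 7 (not isolated), via lithiated silylpropyne 8 (not isolated)
Conditions: 5, Tf2O (1.05 equiv), 2,6-lutidine (1.1 equiv), CH2Cl2, −78 °C; cannulated into 8 (2.5 equiv, from 6 and n-BuLi, THF, −78 °C), −78 to −50 °C
Reagents that add atoms: none
Why: O-triflation followed by SN2 alkylation of the propargylic organolithium (propargyl-selective for the silylpropyne anion) is fast at −78 °C, where an unactivated epoxide is not opened, and the stereocentre is untouched.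

Step 3
Reactants: 9 trimethyl{6-methylidene-8-[(2R)-oxiran-2-yl]oct-1-yn-1-yl}silane
Product: 10 (4R)-4-[3-methylidene-8-(trimethylsilyl)oct-7-yn-1-yl]oxetan-2-one
Conditions: CO (60 bar), [(salph)Al(THF)2][Co(CO)4] (2 mol %; salph = N,N′-bis(3,5-di-tert-butylsalicylidene)-1,2-phenylenediamine dianion), DME, 50 °C
Reagents that add atoms: carbon monoxide, [C-]#[O+]
Why: Ring-expanding carbonylation of an epoxide: the aluminium cation activates the oxirane, [Co(CO)4]− opens it at the unsubstituted CH2, CO inserts and the alkoxide closes onto the acyl cobalt, so the C–O bond at the stereocentre stays intact and (R) is retained.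

Step 4
Reactants: 10 (4R)-4-[3-methylidene-8-(trimethylsilyl)oct-7-yn-1-yl]oxetan-2-one
Product: 12 (4R)-4-[3-hydroperoxy-3-methoxy-8-(trimethylsilyl)oct-7-yn-1-yl]oxetan-2-one, via carbonyl oxide 11 (not isolated)
Conditions: O3, CH2Cl2/MeOH (3:1), −78 °C (Sudan red end-point); N2 purge; concentrated below 20 °C, no reductant
Reagents that add atoms: ozone, [O-][O+]=O; methanol, CO
Why: Ozonolysis with Criegee fragmentation places the carbonyl oxide on the disubstituted carbon and methanol traps it as the hydroperoxy ketal; the alkynylsilane and lactone are inert at −78 °C, and the new ketal centre (about 1:1) is corrected in step 5.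

Step 5
Reactants: 12 (4R)-4-[3-hydroperoxy-3-methoxy-8-(trimethylsilyl)oct-7-yn-1-yl]oxetan-2-one
Product: 15 2-[(3R,6S)-3-methoxy-3-(pent-4-yn-1-yl)-1,2-dioxan-6-yl]acetic acid, via silylated dioxane acid 13 (not isolated), via desilylated epimer mixture 14 (not isolated)
Conditions: Cs2CO3 (1.5 equiv), MeCN (0.01 M), 0 °C to rt; then MeOH (20 equiv), rt; then MeSO3H (3.5 equiv), 0 °C to rt
Reagents that add atoms: methanol, CO
Why: Proposed new method: Cs2CO3 deprotonates the hydroperoxy ketal and the peroxide anion attacks lactone C4 from the back side in a 6-exo-tet SN2 with alkyl–oxygen cleavage (acyl attack would need an 8-membered ring; the strained lactone makes carboxylate a good leaving group), which closes the 1,2-dioxane, inverts C4 (R) to C6 (S) and releases the free acid in one event; the closest known reaction types are the intramolecular opening of oxetanes by hydroperoxides and the SN2 alkyl–O opening of β-lactones by carboxylates and other soft nucleophiles; MeOH/Cs2CO3 then cleaves the alkynylsilane and MeSO3H/MeOH equilibrates the ketal carbon through the ring peroxycarbenium ion to the 3R anomer.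

Step 6
Reactants: 16 oct-1-yne; 17 1-bromopropane
Product: 19 undec-4-yne, via octynyllithium 18 (not isolated)
Conditions: n-BuLi (1.05 equiv), THF, −78 °C; then 17 (1.3 equiv), DMPU, −78 °C to rt
Reagents that add atoms: none
Why: Acetylide alkylation (SN2) of a primary bromide is routine.

Step 7
Reactants: 19 undec-4-yne
Product: 21 undec-1-yne, via potassium undecynide 20 (not isolated)
Conditions: KH (4 equiv), H2N(CH2)3NH2, rt; then 19, rt, 2 h; H2O, 0 °C
Reagents that add atoms: none
Why: Alkyne zipper isomerisation: potassium 3-aminopropylamide walks the triple bond along the unbranched chain, driven by irreversible formation of the terminal acetylide (either chain end gives the same product).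

Step 8
Reactants: 21 undec-1-yne
Product: 23 (1E)-1-iodoundec-1-ene, via alkenylzirconocene 22 (not isolated)
Conditions: Cp2Zr(H)Cl (1.2 equiv), THF, rt; then I2 (1.2 equiv), 0 °C
Reagents that add atoms: iodine, II
Why: Hydrozirconation is a syn addition with zirconium on the terminal carbon, and iodinolysis of the C–Zr bond proceeds with retention, giving only the E vinyl iodide.

Step 9
Reactants: 15 2-[(3R,6S)-3-methoxy-3-(pent-4-yn-1-yl)-1,2-dioxan-6-yl]acetic acid; 23 (1E)-1-iodoundec-1-ene
Product: 24 2-[(3R,6S)-3-[(6E)-hexadec-6-en-4-yn-1-yl]-3-methoxy-1,2-dioxan-6-yl]acetic acid (CNP0298534.1)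
Conditions: PdCl2(PPh3)2 (5 mol %), CuI (10 mol %), Et3N (5 equiv), THF, rt, degassed; pH 4 buffer work-up
Reagents that add atoms: none
Why: Sonogashira coupling: zerovalent palladium inserts into the vinyl iodide with retention of the E geometry and the copper acetylide transmetalates; dialkyl peroxyketals are expected to tolerate these mild conditions, the acid is carried as its ammonium salt, and no stereocentre is touched.

## Compound list

1 | 3-methylbut-3-en-1-ol (isoprenol) | C=C(C)CCO | starting material
2 | (2R)-2-(chloromethyl)oxirane, (R)-epichlorohydrin | ClC[C@H]1CO1 | starting material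
3 | lithium 3-(lithiomethyl)but-3-en-1-olate (dilithiated isoprenol) | [Li]CC(=C)CCO[Li] | intermediate
4 | (2R)-1-chloro-5-methylideneheptane-2,7-diol (formed as its dilithium alkoxide) | ClC[C@H](O)CCC(=C)CCO | intermediate
5 | 3-methylidene-5-[(2R)-oxiran-2-yl]pentan-1-ol | OCCC(=C)CC[C@@H]1CO1 | intermediate
6 | trimethyl(prop-1-yn-1-yl)silane | CC#C[Si](C)(C)C | starting material
7 | 3-methylidene-5-[(2R)-oxiran-2-yl]pentyl trifluoromethanesulfonate | FC(F)(F)S(=O)(=O)OCCC(=C)CC[C@@H]1CO1 | intermediate
8 | [3-(trimethylsilyl)prop-2-yn-1-yl]lithium | [Li]CC#C[Si](C)(C)C | intermediate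
9 | trimethyl{6-methylidene-8-[(2R)-oxiran-2-yl]oct-1-yn-1-yl}silane | C[Si](C)(C)C#CCCCC(=C)CC[C@@H]1CO1 | intermediate
10 | (4R)-4-[3-methylidene-8-(trimethylsilyl)oct-7-yn-1-yl]oxetan-2-one | C[Si](C)(C)C#CCCCC(=C)CC[C@@H]1CC(=O)O1 | intermediate
11 | carbonyl oxide (ketone O-oxide) at C3 of the side chain of 10 | C[Si](C)(C)C#CCCCC(=[O+][O-])CC[C@@H]1CC(=O)O1 | intermediate
12 | (4R)-4-[3-hydroperoxy-3-methoxy-8-(trimethylsilyl)oct-7-yn-1-yl]oxetan-2-one (both epimers at the ketal carbon) | C[Si](C)(C)C#CCCCC(OC)(OO)CC[C@@H]1CC(=O)O1 | intermediate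
13 | 2-{(6S)-3-methoxy-3-[5-(trimethylsilyl)pent-4-yn-1-yl]-1,2-dioxan-6-yl}acetic acid (C3 epimers, cesium salt in the flask) | C[Si](C)(C)C#CCCCC1(OC)CC[C@@H](CC(=O)O)OO1 | intermediate
14 | 2-[(6S)-3-methoxy-3-(pent-4-yn-1-yl)-1,2-dioxan-6-yl]acetic acid (C3 epimers, cesium salt in the flask) | C#CCCCC1(OC)CC[C@@H](CC(=O)O)OO1 | intermediate
15 | 2-[(3R,6S)-3-methoxy-3-(pent-4-yn-1-yl)-1,2-dioxan-6-yl]acetic acid | C#CCCC[C@]1(OC)CC[C@@H](CC(=O)O)OO1 | intermediate
16 | oct-1-yne | CCCCCCC#C | starting material
17 | 1-bromopropane | CCCBr | starting material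
18 | oct-1-yn-1-yllithium | CCCCCCC#C[Li] | intermediate
19 | undec-4-yne | CCCC#CCCCCCC | intermediate
20 | potassium undec-1-yn-1-ide | CCCCCCCCCC#C[K] | intermediate
21 | undec-1-yne | CCCCCCCCCC#C | intermediate
22 | chloridobis(cyclopentadienyl)[(1E)-undec-1-en-1-yl]zirconium | CCCCCCCCC/C=C/[Zr](Cl)(C1C=CC=C1)C1C=CC=C1 | intermediate
23 | (1E)-1-iodoundec-1-ene | CCCCCCCCC/C=C/I | intermediate
24 | 2-[(3R,6S)-3-[(6E)-hexadec-6-en-4-yn-1-yl]-3-methoxy-1,2-dioxan-6-yl]acetic acid | CCCCCCCCC/C=C/C#CCCC[C@]1(OC)CC[C@@H](CC(=O)O)OO1 | target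

## Step count and risks

Total steps: 9. Longest linear sequence: 6 (steps 1, 2, 3, 4, 5, 9).

**Step 5 (the new ring closure).** The peroxide anion could attack the lactone carbonyl intermolecularly, the product carboxylate could open unreacted lactone, or the equilibration could stall. The fallback uses known chemistry only; it sets out from 9 and comes back at 15. Trimethylsulfoxonium iodide and KOt-Bu in t-BuOH at 50 °C expand the oxirane of 9 to the oxetane with retention and cleave the alkynylsilane, giving (2R)-2-(3-methylideneoct-7-yn-1-yl)oxetane F1. Ozonolysis in CH2Cl2/MeOH at −78 °C gives (2R)-2-(3-hydroperoxy-3-methoxyoct-7-yn-1-yl)oxetane F2. A Lewis acid (Yb(OTf)3 or TMSOTf, CH2Cl2, low temperature) brings about the known intramolecular 6-exo opening of the oxetane by the hydroperoxide with inversion, giving 2-[(6S)-3-methoxy-3-(pent-4-yn-1-yl)-1,2-dioxan-6-yl]ethan-1-ol F3 as C3 epimers. TsOH in MeOH equilibrates these to 2-[(3R,6S)-3-methoxy-3-(pent-4-yn-1-yl)-1,2-dioxan-6-yl]ethan-1-ol F4. TEMPO (cat.) and PhI(OAc)2 in MeCN/water oxidise the primary alcohol through 2-[(3R,6S)-3-methoxy-3-(pent-4-yn-1-yl)-1,2-dioxan-6-yl]acetaldehyde F5 to acid 15.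

**Step 3 (carbonylation).** The Lewis-acidic cation may trigger epoxide-to-ketone rearrangement or attack by the nearby 1,1-disubstituted alkene, and the alkynylsilane may interfere with the cobalt carbonyl. The fallback sets out from 9 and comes back at 10; the stereocentre is then set by a catalyst instead of being carried from the epoxide. H5IO6 in Et2O/THF cleaves the terminal epoxide to 4-methylidene-9-(trimethylsilyl)non-8-ynal F6. A cinchona-catalysed acyl halide–aldehyde cyclocondensation (AcCl, i-Pr2NEt, LiClO4, O-trimethylsilylquinine or O-trimethylsilylquinidine, whichever pseudoenantiomer gives 4R, CH2Cl2/Et2O, −78 °C) then builds lactone 10.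

**Step 1 (dianion opening of epichlorohydrin).** Metalation may be incomplete, the product epoxide may be alkylated a second time, and some direct chloride displacement would erode the ee. The fallback sets out from 1 and 2 and comes back at 5, replacing the dilithio species by a protected allylic Grignard reagent. TBSCl and imidazole give tert-butyldimethyl[(3-methylbut-3-en-1-yl)oxy]silane F7. Ene-type allylic chlorination (Ca(OCl)2, CO2, CH2Cl2/H2O; minor trisubstituted isomer removed) gives tert-butyl{[3-(chloromethyl)but-3-en-1-yl]oxy}dimethylsilane F8. Mg in THF gives {2-[2-(tert-butyldimethylsilyloxy)ethyl]prop-2-en-1-yl}magnesium chloride F9. This opens 2 under CuI catalysis at −40 °C to (2R)-7-[(tert-butyldimethylsilyl)oxy]-1-chloro-5-methylideneheptan-2-ol F10. Aqueous NaOH closes it to tert-butyldimethyl({3-methylidene-5-[(2R)-oxiran-2-yl]pentyl}oxy)silane F11, and TBAF in THF releases 5.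

Further compounds
F1 | step 5 | (2R)-2-(3-methylideneoct-7-yn-1-yl)oxetane | C#CCCCC(=C)CC[C@@H]1CCO1
F2 | step 5 | (2R)-2-(3-hydroperoxy-3-methoxyoct-7-yn-1-yl)oxetane | C#CCCCC(OC)(OO)CC[C@@H]1CCO1
F3 | step 5 | 2-[(6S)-3-methoxy-3-(pent-4-yn-1-yl)-1,2-dioxan-6-yl]ethan-1-ol (C3 epimers) | C#CCCCC1(OC)CC[C@@H](CCO)OO1
F4 | step 5 | 2-[(3R,6S)-3-methoxy-3-(pent-4-yn-1-yl)-1,2-dioxan-6-yl]ethan-1-ol | C#CCCC[C@]1(OC)CC[C@@H](CCO)OO1
F5 | step 5 | 2-[(3R,6S)-3-methoxy-3-(pent-4-yn-1-yl)-1,2-dioxan-6-yl]acetaldehyde | C#CCCC[C@]1(OC)CC[C@@H](CC=O)OO1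
F6 | step 3 | 4-methylidene-9-(trimethylsilyl)non-8-ynal | C[Si](C)(C)C#CCCCC(=C)CCC=O
F7 | step 1 | tert-butyldimethyl[(3-methylbut-3-en-1-yl)oxy]silane | C=C(C)CCO[Si](C)(C)C(C)(C)C
F8 | step 1 | tert-butyl{[3-(chloromethyl)but-3-en-1-yl]oxy}dimethylsilane | C=C(CCl)CCO[Si](C)(C)C(C)(C)C
F9 | step 1 | {2-[2-(tert-butyldimethylsilyloxy)ethyl]prop-2-en-1-yl}magnesium chloride | C=C(C[Mg]Cl)CCO[Si](C)(C)C(C)(C)C
F10 | step 1 | (2R)-7-[(tert-butyldimethylsilyl)oxy]-1-chloro-5-methylideneheptan-2-ol | ClC[C@H](O)CCC(=C)CCO[Si](C)(C)C(C)(C)C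
F11 | step 1 | tert-butyldimethyl({3-methylidene-5-[(2R)-oxiran-2-yl]pentyl}oxy)silane | C=C(CCO[Si](C)(C)C(C)(C)C)CC[C@@H]1CO1
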